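**Examiner:** At 4.00 min maple, ash and larch still hold 59.3%, 39.7% and 23.7% of their substrate, and the readings have nearly stopped moving. Why does a reaction stall with substrate present?

**Candidate:** Maple was charged with more partner than substrate, yet its mono adduct reaches 40.6%. So I suppose partner has a second exit: beside the step with substrate, at rate k·c(substrate)·c(partner), a first-order loss at rate k′·c(partner).

in all of them: substrate 0.20 M
- maple: partner 0.25 M; run made earlier
- ash: partner 0.43 M; run made earlier
- larch: partner 0.66 M; run made earlier
- teal: partner 0.300 M; time 5.0 min
- violet: partner 0.600 M; time 5.0 min

| run | time / min | substrate / % | mono adduct / % |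
|---|---|---|---|
| maple | 0.250 | 69.7 | 26.3 |
| maple | 0.667 | 64.2 | 33.2 |
| maple | 1.50 | 60.7 | 38.6 |
| maple | 4.00 | 59.3 | 40.6 |
| ash | 0.250 | 53.9 | 34.7 |
| ash | 0.667 | 47.9 | 48.0 |
| ash | 1.50 | 42.5 | 57.6 |
| ash | 4.00 | 39.7 | 60.8 |
| larch | 0.833 | 29.8 | 63.9 |
| larch | 2.00 | 24.6 | 74.9 |
| larch | 2.50 | 23.2 | 75.3 |
| larch | 4.00 | 23.7 | 77.9 |

(readings scatter by 0.5 percentage points)

1. part of the substrate that has reacted at the end, teal
2. part of the substrate that has reacted at the end, violet
3. what raising the concentration of partner from its lowest to its highest value here does to the part of the substrate that has reacted (changes below 5 percentage points count as none) (it rises / it falls / no change)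



**Examiner:** Your reckoning?

**Candidate:** Divide one rate by the other. Time and c(partner) cancel, so each substrate consumed costs one partner plus κ/c(substrate) more, with κ = k′/k. Integrated to the stall, with s the fraction of substrate left, the partner charge equals the substrate charge times (1 − s) plus κ ln(1/s). The last readings of maple, ash and larch then give 0.323 M, 0.335 M and 0.352 M. Their mean, 0.337 M, is my break-even concentration κ, a selectivity factor: the c(substrate) at which partner is lost equally to both exits.

**Examiner:** Teal and violet?

**Candidate:** The asked time lies beyond the last readings, so I take both as stalled. One Newton step from half left gives teal 46.2%, and one from a quarter left gives violet 73.9%. So the conversion rises.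

**Examiner:** But your κ, as read from these runs, is higher in larch than in maple.

**Candidate:** It does, and I cannot explain that. The two end values put teal at 45.1% and 47.2%.

The forecast, resting on “second-order consumption that stops when the active agent dies”, gives teal 46.8% (44.5% to 49%), violet 73% (70.5% to 75.5%), and for the trend: it rises. My teal figure lies below its value and my violet figure above.

The flasks give teal 46.7% and violet 74.3%, and for the trend: it rises, by 28 percentage points.

    substrate + partner → mono adduct + released group (k = 0.309 M⁻¹ s⁻¹)
    partner + mono adduct ⇌ double product + released group (K = 0.270, k = 0.343 M⁻¹ s⁻¹)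
    partner + released group ⇌ idle adduct, settled at all times (K = 82.3 M⁻¹)
    partner → decomposed reagent (k = 0.101 s⁻¹)

Teal ends with 0.025% of its partner unbound against 53% of its substrate, so partner is the limiting reagent at 1.50 equivalents. With that s, κ ln(1/s) is 0.214 M, and teal holds 0.206 M of decomposed reagent. A neighbour of teal has 0.34 M of substrate, which makes 0.882 equiv of partner. The same Newton step from half left gives it a conversion of 39.8%, and that flask gives 39.5%.

The data come from a simulation from invented constants; noise was put on by code.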